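Target reads 0.2% in the delta run at 120 min, under the scatter of 0.5 percentage points, while intermediate A reads 20.4%. The reckoning therefore follows one step: substrate plus reagent to intermediate A.

- delta: substrate 20 mM; reagent 0.40 equiv (fed, over 1.0 h); run made earlier
- flask: substrate 20 mM; reagent 0.800 equiv (fed, over 1.0 h); time 6.0 h

delta run (percent of the substrate charged)

| time / min | substrate / % | intermediate A / % | target / % |
|---|---|---|---|
| 15.0 | 98.9 | 0.4 | 0.6 |
| 40.0 | 93.7 | 4.2 | 0 |
| 80.0 | 83.1 | 13.1 | 0.8 |
| 120 | 77.1 | 20.4 | 0.2 |

(each reading ± 0.5 percentage points)

- why nothing more happens at 6.0 h, or that something still does (it is still moving / all of the substrate has reacted / forward and back rates have come level / the reagent has run out first)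
- share of the substrate used up at 6.0 h
- intermediate A at 6.0 h, in percent of the substrate charged
- amount of target if the flask were left three thousand times as long, in percent of the substrate charged

- steps under discussion: 2 reagent -> homo dimer; intermediate C -> target; intermediate C -> side product; substrate + reagent <-> intermediate B; reagent + target -> over-reaction product; substrate + reagent <-> intermediate A; intermediate B -> intermediate C
- the reaction counts as stopped when no species that holds the substrate changes by six tenths of a point or more over the second half of the time

Let s and r be substrate and reagent as fractions of the substrate charged, q the equivalents of reagent, and τ the time since the reagent arrived. The reagent is the limiting reagent here, and on this one step s − r stays at 1 − q. So the second-order rate λ·s·r integrates in closed form: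

ln(s/r) = ln(1/q) + (1 − q)·λ·τ

The two delta readings after the feed give λ = 0.565 h⁻¹, the clock rate: rate constant times substrate charge.

My reckoning takes two extreme versions of the flask:

reagent charged at the start, τ = 6.0 h: conversion 66.3%

reagent charged at the end of the feed, τ = 5.00 h: conversion 63.3%

Fed reagent arrives between those moments, so I expect the flask between them. The first version still gains 13 points over the second half of the time, so it is still moving. In the delta run, intermediate A already trails conversion by 2.5 points. The clock says nothing about target.

The forecast says it is still moving, with conversion 65% (58% to 71%), intermediate A 61% (53% to 67%) and long-time target 45% (12% to 75%), the last being “only a rough guess”.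

    2 reagent → homo dimer (k = 5.30 M⁻¹ h⁻¹)
    intermediate C → target (k = 0.0710 h⁻¹)
    intermediate C → side product (k = 0.470 h⁻¹)
    substrate + reagent ⇌ intermediate B (K = 21.0 M⁻¹, k = 5.70 M⁻¹ h⁻¹)
    reagent + target → over-reaction product (k = 11.0 M⁻¹ h⁻¹)
    substrate + reagent ⇌ intermediate A (K = 3100 M⁻¹, k = 32.0 M⁻¹ h⁻¹)
    intermediate B → intermediate C (k = 0.540 h⁻¹)

The answer for the flask at 6.0 h is "it is still moving", with conversion 61.6%, below 63.3%, intermediate A 54.5% and long-time target 1.76%. At 6.00 h this flask holds 0.929 mM of homo dimer. For the neighbour flask with 8.0 mM of substrate, the clock rate scales to 0.226 h⁻¹, and the same two extremes give 44.7% and 48.7%. That neighbour flask reaches a conversion of 47.5%.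

The runs are calculated with made-up constants.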